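**Retrosynthetic overview**
1. Endgame: the enone comes from an allylic silyl ether; the two esters go onto a differentiated trans-diol (angelate on the neopentyl oxygen first, (2R,3R)-epoxyangelate on the allylic oxygen second).
2. The seven-membered ring is formed last, by ring-closing metathesis between a vinyl and an isopropenyl arm held cis on the cyclohexene.
3. Key C–C bond: Brown (Z)-γ-(methoxymethoxy)allylboration of a non-enolisable neopentyl aldehyde joins the C12 ring fragment to the C3 allyl ether fragment and sets both carbinol centres (syn; one free OH, one MOM ether).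
4. The aldehyde comes from an Ireland–Claisen rearrangement of a tertiary allylic isobutyrate, which delivers the CMe2 carbon cis to the isopropenyl group.
5. The six-membered ring and the first stereocentre are bought as (S)-(+)-carvone; cis-carveol, directed epoxidation and a selenide-mediated epoxide-to-allylic-alcohol transposition prepare the Claisen substrate.

Assumption: (S)-(+)-carvone, angelic acid, allyl alcohol and (−)-Ipc2BOMe [from (+)-α-pinene] are bought. Abbreviations: TBS = tert-butyldimethylsilyl, MOM = methoxymethyl, PMB = 4-methoxybenzyl, Ipc = isopinocampheyl. Bicyclic names use benzo[7]annulene numbering (C4a/C9a ring fusion, C5 = CMe2, C6/C7 oxygenated, C2 = carbinol or ketone carbon).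

**Step 1**
Reactants: 1 (S)-(+)-carvone, (5S)-2-methyl-5-(prop-1-en-2-yl)cyclohex-2-en-1-one
Product: 2 (1S,5S)-cis-carveol [(1S,5S)-2-methyl-5-(prop-1-en-2-yl)cyclohex-2-en-1-ol; OH cis to isopropenyl]
Conditions: NaBH4, CeCl3·7H2O, MeOH, 0 °C
Reagents that add atoms: none
Why: Luche 1,2-reduction, in which axial hydride attack gives the equatorial alcohol cis to the isopropenyl group (new centre 1S).

**Step 2**
Reactants: 2 (1S,5S)-cis-carveol
Product: 3 (1S,2S,4R,6R)-1-methyl-4-(prop-1-en-2-yl)-7-oxabicyclo[4.1.0]heptan-2-ol (OH, epoxide O and isopropenyl all on one face)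
Conditions: VO(acac)2 (cat.), t-BuOOH, CH2Cl2, 0 °C → rt
Reagents that add atoms: tert-butyl hydroperoxide CC(C)(C)OO
Why: Hydroxyl-directed vanadium-catalysed epoxidation delivers oxygen syn to the allylic OH, so the epoxide lies on the isopropenyl face, and it leaves the isolated isopropenyl alkene alone.

**Step 3**
Reactants: 3 the epoxy alcohol
Product: 4 (1S,2S,3S,5R)-2-methyl-3-(phenylselanyl)-5-(prop-1-en-2-yl)cyclohexane-1,2-diol
Conditions: PhSeSePh, NaBH4, EtOH, rt; then 3, reflux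
Reagents that add atoms: diphenyl diselenide c1ccc(cc1)[Se][Se]c1ccccc1
Why: SN2 epoxide opening by selenolate at the secondary carbon is trans-diaxial (Fürst–Plattner) with the isopropenyl group equatorial, inverts that carbon and leaves the tertiary C–O bond and its configuration untouched.

**Step 4**
Reactants: 4 the hydroxy selenide
Product: 6 (1S,2R,5R)-2-methyl-5-(prop-1-en-2-yl)cyclohex-3-ene-1,2-diol, via selenoxide 5 (not isolated)
Conditions: 30% H2O2, NaHCO3, THF, 0 °C → rt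
Reagents that add atoms: none
Why: Selenide oxidation and selenoxide syn-elimination can only go toward the ring CH2 (the carbinol carbon has no hydrogen), giving the tertiary allylic alcohol without touching a stereocentre.

**Step 5**
Reactants: 6 the allylic diol
Product: 7 (1R,4R,6S)-6-(TBSO)-1-methyl-4-(prop-1-en-2-yl)cyclohex-2-en-1-ol
Conditions: TBSCl, imidazole, DMF, 0 °C → rt
Reagents that add atoms: tert-butyldimethylsilyl chloride CC(C)(C)[Si](C)(C)Cl
Why: Silyl ether formation is selective for the secondary over the tertiary hydroxyl on steric grounds.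

**Step 6**
Reactants: 7 the tertiary allylic alcohol
Product: 8 (1R,4R,6S)-6-(TBSO)-1-methyl-4-(prop-1-en-2-yl)cyclohex-2-en-1-yl 2-methylpropanoate
Conditions: n-BuLi, THF, −78 °C; i-PrCOCl, −78 → 0 °C
Reagents that add atoms: isobutyryl chloride CC(C)C(=O)Cl
Why: Acylation of the preformed lithium alkoxide forces esterification of the hindered tertiary alcohol, and the low temperature keeps the neighbouring silyl group from migrating.

**Step 7**
Reactants: 8 the tertiary allylic isobutyrate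
Product: 11 2-[(1S,4S,6R)-4-(TBSO)-3-methyl-6-(prop-1-en-2-yl)cyclohex-2-en-1-yl]-2-methylpropanoic acid, via silyl ketene acetal 9 (not isolated), via trimethylsilyl ester 10 (not isolated)
Conditions: LiN(i-Pr)2, TMSCl, Et3N, THF, −78 °C → 60 °C; then MeOH/H2O, citric acid
Reagents that add atoms: none
Why: The Ireland–Claisen [3,3] rearrangement is suprafacial, so the CMe2 carbon bonds to the ring on the face of the departing ester oxygen, cis to the isopropenyl group (new centre 1S), and the tetrasubstituted ketene acetal has no E/Z issue.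

**Step 8**
Reactants: 11 the acid
Product: 12 2-[(1S,4S,6R)-4-(TBSO)-3-methyl-6-(prop-1-en-2-yl)cyclohex-2-en-1-yl]-2-methylpropan-1-ol
Conditions: LiAlH4, THF, 0 °C → reflux
Reagents that add atoms: none
Why: Hydride reduction of the carboxylic acid to the primary alcohol leaves the silyl ether and the alkenes unchanged.

**Step 9**
Reactants: 12 the neopentyl alcohol
Product: 13 2-[(1S,4S,6R)-4-(TBSO)-3-methyl-6-(prop-1-en-2-yl)cyclohex-2-en-1-yl]-2-methylpropanal
Conditions: Dess–Martin periodinane, NaHCO3, CH2Cl2, rt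
Reagents that add atoms: none
Why: Dess–Martin oxidation gives an aldehyde with no α-hydrogen, so it can neither enolise nor epimerise.

**Step 10**
Reactants: 14 allyl alcohol (prop-2-en-1-ol)
Product: 15 allyl methoxymethyl ether [3-(methoxymethoxy)prop-1-ene]
Conditions: MOMCl, i-Pr2NEt, CH2Cl2, 0 °C → rt
Reagents that add atoms: chloromethyl methyl ether COCCl
Why: Simple O-alkylation of a primary alcohol (MOM ether formation).

**Step 11 (key fragment union)**
Reactants: 13 the neopentyl aldehyde, 15 allyl methoxymethyl ether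
Product: 18 (3R,4R)-2-[(1S,4S,6R)-4-(TBSO)-3-methyl-6-(prop-1-en-2-yl)cyclohex-2-en-1-yl]-4-(methoxymethoxy)-2-methylhex-5-en-3-ol, via Z-alkoxyallylborane 16 (not isolated), via borinate 17 (not isolated)
Conditions: 15, s-BuLi, THF, −78 °C; (−)-Ipc2BOMe; BF3·OEt2; then 13, −78 °C; NaOH, H2O2
Reagents that add atoms: none
Why: Brown asymmetric γ-alkoxyallylboration (carbonyl allylation) runs through a chair Zimmerman–Traxler transition state, so the Z-allylborane gives the syn 1,2-diol monoether and the Ipc groups from (+)-α-pinene direct attack to the aldehyde Si face, setting 3R,4R under reagent control.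

**Step 12**
Reactants: 18 the diene alcohol
Product: 19 (2S,4aS,6R,7R,9aR)-2-(TBSO)-7-(methoxymethoxy)-3,5,5,9-tetramethyl-2,4a,5,6,7,9a-hexahydro-1H-benzo[7]annulen-6-ol
Conditions: second-generation Grubbs catalyst RuCl2(=CHPh)(PCy3)(H2IMes) (5 mol %), CH2Cl2, 40 °C
Reagents that add atoms: none
Why: Ring-closing metathesis between the vinyl and isopropenyl arms, held cis on the cyclohexene, closes the seven-membered ring with loss of ethylene while the hindered trisubstituted ring alkene stays out.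

**Step 13**
Reactants: 19 the bicyclic alcohol, 20 angelic acid [(2Z)-2-methylbut-2-enoic acid]
Product: 22 (2S,4aS,6R,7R,9aR)-2-(TBSO)-7-(methoxymethoxy)-3,5,5,9-tetramethyl-2,4a,5,6,7,9a-hexahydro-1H-benzo[7]annulen-6-yl (2Z)-2-methylbut-2-enoate, via mixed anhydride 21 (not isolated)
Conditions: 20, 2,4,6-Cl3C6H2COCl, Et3N, toluene, rt; then 19, 80 °C
Reagents that add atoms: none
Why: Yamaguchi-type mixed-anhydride esterification without a nucleophilic catalyst acylates the hindered secondary alcohol while avoiding Z-to-E isomerisation of the angelate to the tiglate.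

**Step 14**
Reactants: 22 the MOM-protected angelate
Product: 24 (2S,4aS,6R,7R,9aR)-2-(TBSO)-7-hydroxy-3,5,5,9-tetramethyl-2,4a,5,6,7,9a-hexahydro-1H-benzo[7]annulen-6-yl (2Z)-2-methylbut-2-enoate, via bromomethyl ether 23 (not isolated)
Conditions: Me2BBr, CH2Cl2, −78 °C; then NaHCO3, THF/H2O
Reagents that add atoms: none
Why: Dimethylboron bromide cleaves the acetal C–O bond of the MOM group at −78 °C and the bromomethyl ether hydrolyses on work-up, conditions that spare the silyl ether, the ester and the alkenes.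

**Step 15**
Reactants: 20 angelic acid
Product: 25 (2Z)-2-methylbut-2-en-1-ol
Conditions: LiAlH4, Et2O, 0 °C
Reagents that add atoms: none
Why: Hydride 1,2-reduction of the conjugated acid gives the allylic alcohol with the Z geometry retained.

**Step 16**
Reactants: 25 (2Z)-2-methylbut-2-en-1-ol
Product: 26 [(2S,3R)-2,3-dimethyloxiran-2-yl]methanol
Conditions: Ti(OiPr)4, L-(+)-diethyl tartrate, t-BuOOH, 4 Å MS, CH2Cl2, −20 °C
Reagents that add atoms: tert-butyl hydroperoxide CC(C)(C)OO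
Why: Sharpless asymmetric epoxidation, in which L-(+)-tartrate selects the alkene face that gives the 2S,3R epoxide and the stereospecific oxygen transfer keeps the two methyl groups trans.

**Step 17**
Reactants: 26 the epoxy alcohol
Product: 27 (2R,3R)-2,3-dimethyloxirane-2-carboxylic acid (epoxyangelic acid)
Conditions: RuCl3·xH2O (cat.), NaIO4, CCl4/MeCN/H2O, rt
Reagents that add atoms: water O
Why: Ruthenium tetroxide oxidation of the primary alcohol to the acid leaves the epoxide intact (the C2 descriptor changes from S to R only through CIP priorities).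

**Step 18**
Reactants: 24 the hydroxy angelate, 27 epoxyangelic acid
Product: 29 (2S,4aS,6R,7R,9aR)-2-(TBSO)-3,5,5,9-tetramethyl-6-{[(2Z)-2-methylbut-2-enoyl]oxy}-2,4a,5,6,7,9a-hexahydro-1H-benzo[7]annulen-7-yl (2R,3R)-2,3-dimethyloxirane-2-carboxylate, via mixed anhydride 28 (not isolated)
Conditions: 27, 2,4,6-Cl3C6H2COCl, Et3N, toluene, rt; then 24, DMAP, rt
Reagents that add atoms: none
Why: Yamaguchi esterification of the allylic alcohol with an acid that has no α-hydrogen and therefore cannot epimerise, the small amount of diastereomer from the minor acid enantiomer being removed by chromatography.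

**Step 19**
Reactants: 29 the silyl-protected diester
Product: 30 (2S,4aS,6R,7R,9aR)-2-hydroxy-3,5,5,9-tetramethyl-6-{[(2Z)-2-methylbut-2-enoyl]oxy}-2,4a,5,6,7,9a-hexahydro-1H-benzo[7]annulen-7-yl (2R,3R)-2,3-dimethyloxirane-2-carboxylate
Conditions: HF·pyridine, pyridine, THF, 0 °C → rt
Reagents that add atoms: none
Why: Buffered fluoride desilylation removes the allylic TBS ether under non-basic conditions that avoid acyl migration, ester cleavage and opening of the electron-poor epoxide.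

**Step 20**
Reactants: 30 the allylic alcohol
Product: 31 target, (4aS,6R,7R,9aR)-3,5,5,9-tetramethyl-6-{[(2Z)-2-methylbut-2-enoyl]oxy}-2-oxo-2,4a,5,6,7,9a-hexahydro-1H-benzo[7]annulen-7-yl (2R,3R)-2,3-dimethyloxirane-2-carboxylate
Conditions: Dess–Martin periodinane, NaHCO3, CH2Cl2, 0 °C → rt
Reagents that add atoms: none
Why: Dess–Martin oxidation of the allylic alcohol gives the enone under buffered, non-basic conditions, so the γ ring-fusion centre is not epimerised.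

**Compound list**
1 | (S)-(+)-carvone | CC1=CC[C@@H](CC1=O)C(C)=C | starting material
2 | (1S,5S)-cis-carveol | CC1=CC[C@@H](C[C@@H]1O)C(C)=C | intermediate
3 | (1S,2S,4R,6R)-1-methyl-4-(prop-1-en-2-yl)-7-oxabicyclo[4.1.0]heptan-2-ol | O[C@H]1C[C@@H](C(C)=C)C[C@H]2O[C@@]12C | intermediate
4 | (1S,2S,3S,5R)-2-methyl-3-(phenylselanyl)-5-(prop-1-en-2-yl)cyclohexane-1,2-diol | O[C@H]1C[C@@H](C(C)=C)C[C@H]([Se]c2ccccc2)[C@@]1(C)O | intermediate
5 | selenoxide of 4 (mixture at Se) | O[C@H]1C[C@@H](C(C)=C)C[C@H]([Se](=O)c2ccccc2)[C@@]1(C)O | intermediate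
6 | (1S,2R,5R)-2-methyl-5-(prop-1-en-2-yl)cyclohex-3-ene-1,2-diol | O[C@H]1C[C@@H](C(C)=C)C=C[C@@]1(C)O | intermediate
7 | (1R,4R,6S)-6-(TBSO)-1-methyl-4-(prop-1-en-2-yl)cyclohex-2-en-1-ol | CC(C)(C)[Si](C)(C)O[C@H]1C[C@@H](C(C)=C)C=C[C@@]1(C)O | intermediate
8 | (1R,4R,6S)-6-(TBSO)-1-methyl-4-(prop-1-en-2-yl)cyclohex-2-en-1-yl 2-methylpropanoate | CC(C)(C)[Si](C)(C)O[C@H]1C[C@@H](C(C)=C)C=C[C@@]1(C)OC(=O)C(C)C | intermediate
9 | trimethylsilyl ketene acetal of 8 | CC(C)(C)[Si](C)(C)O[C@H]1C[C@@H](C(C)=C)C=C[C@@]1(C)OC(O[Si](C)(C)C)=C(C)C | intermediate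
10 | trimethylsilyl ester of 11 | C=C(C)[C@@H]1C[C@H](O[Si](C)(C)C(C)(C)C)C(C)=C[C@@H]1C(C)(C)C(=O)O[Si](C)(C)C | intermediate
11 | 2-[(1S,4S,6R)-4-(TBSO)-3-methyl-6-(prop-1-en-2-yl)cyclohex-2-en-1-yl]-2-methylpropanoic acid | C=C(C)[C@@H]1C[C@H](O[Si](C)(C)C(C)(C)C)C(C)=C[C@@H]1C(C)(C)C(=O)O | intermediate
12 | 2-[(1S,4S,6R)-4-(TBSO)-3-methyl-6-(prop-1-en-2-yl)cyclohex-2-en-1-yl]-2-methylpropan-1-ol | C=C(C)[C@@H]1C[C@H](O[Si](C)(C)C(C)(C)C)C(C)=C[C@@H]1C(C)(C)CO | intermediate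
13 | 2-[(1S,4S,6R)-4-(TBSO)-3-methyl-6-(prop-1-en-2-yl)cyclohex-2-en-1-yl]-2-methylpropanal | C=C(C)[C@@H]1C[C@H](O[Si](C)(C)C(C)(C)C)C(C)=C[C@@H]1C(C)(C)C=O | intermediate
14 | allyl alcohol | C=CCO | starting material
15 | allyl methoxymethyl ether | C=CCOCOC | intermediate
16 | [(2Z)-3-(methoxymethoxy)prop-2-en-1-yl]diisopinocampheylborane (Ipc from (+)-α-pinene) | COCO/C=C\CB([C@@H]1C[C@@H]2C[C@H]([C@H]1C)C2(C)C)[C@@H]1C[C@@H]2C[C@H]([C@H]1C)C2(C)C | intermediate
17 | diisopinocampheylborinate of 18 (O–B(Ipc)2 at C3) | C=C(C)[C@@H]1C[C@H](O[Si](C)(C)C(C)(C)C)C(C)=C[C@@H]1C(C)(C)[C@@H](OB([C@@H]2C[C@@H]3C[C@H]([C@H]2C)C3(C)C)[C@@H]2C[C@@H]3C[C@H]([C@H]2C)C3(C)C)[C@H](OCOC)C=C | intermediate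
18 | (3R,4R)-2-[(1S,4S,6R)-4-(TBSO)-3-methyl-6-(prop-1-en-2-yl)cyclohex-2-en-1-yl]-4-(methoxymethoxy)-2-methylhex-5-en-3-ol | C=C(C)[C@@H]1C[C@H](O[Si](C)(C)C(C)(C)C)C(C)=C[C@@H]1C(C)(C)[C@@H](O)[C@H](OCOC)C=C | intermediate
19 | (2S,4aS,6R,7R,9aR)-2-(TBSO)-7-(methoxymethoxy)-3,5,5,9-tetramethyl-2,4a,5,6,7,9a-hexahydro-1H-benzo[7]annulen-6-ol | O[C@H]1[C@H](OCOC)C=C(C)[C@@H]2C[C@H](O[Si](C)(C)C(C)(C)C)C(C)=C[C@@H]2C1(C)C | intermediate
20 | angelic acid, (2Z)-2-methylbut-2-enoic acid | C/C=C(/C)C(=O)O | starting material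
21 | (2Z)-2-methylbut-2-enoic 2,4,6-trichlorobenzoic anhydride | C/C=C(/C)C(=O)OC(=O)c1c(Cl)cc(Cl)cc1Cl | intermediate
22 | 6-O-angeloyl 7-O-MOM 2-O-TBS bicycle (angelate of 19) | C/C=C(/C)C(=O)O[C@H]1[C@H](OCOC)C=C(C)[C@@H]2C[C@H](O[Si](C)(C)C(C)(C)C)C(C)=C[C@@H]2C1(C)C | intermediate
23 | 7-O-bromomethyl ether corresponding to 22 | C/C=C(/C)C(=O)O[C@H]1[C@H](OCBr)C=C(C)[C@@H]2C[C@H](O[Si](C)(C)C(C)(C)C)C(C)=C[C@@H]2C1(C)C | intermediate
24 | (2S,4aS,6R,7R,9aR)-2-(TBSO)-7-hydroxy-3,5,5,9-tetramethyl-2,4a,5,6,7,9a-hexahydro-1H-benzo[7]annulen-6-yl (2Z)-2-methylbut-2-enoate | C/C=C(/C)C(=O)O[C@H]1[C@H](O)C=C(C)[C@@H]2C[C@H](O[Si](C)(C)C(C)(C)C)C(C)=C[C@@H]2C1(C)C | intermediate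
25 | (2Z)-2-methylbut-2-en-1-ol | C/C=C(/C)CO | intermediate
26 | [(2S,3R)-2,3-dimethyloxiran-2-yl]methanol | OC[C@]1(C)O[C@@H]1C | intermediate
27 | (2R,3R)-2,3-dimethyloxirane-2-carboxylic acid | OC(=O)[C@]1(C)O[C@@H]1C | intermediate
28 | (2R,3R)-2,3-dimethyloxirane-2-carboxylic 2,4,6-trichlorobenzoic anhydride | O=C(OC(=O)c1c(Cl)cc(Cl)cc1Cl)[C@]2(C)O[C@@H]2C | intermediate
29 | 2-O-TBS ether of the diester (see step 18) | C/C=C(/C)C(=O)O[C@H]1[C@H](OC(=O)[C@]2(C)O[C@@H]2C)C=C(C)[C@@H]2C[C@H](O[Si](C)(C)C(C)(C)C)C(C)=C[C@@H]2C1(C)C | intermediate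
30 | (2S)-allylic alcohol of the diester (see step 19) | C/C=C(/C)C(=O)O[C@H]1[C@H](OC(=O)[C@]2(C)O[C@@H]2C)C=C(C)[C@@H]2C[C@H](O)C(C)=C[C@@H]2C1(C)C | intermediate
31 | (4aS,6R,7R,9aR)-3,5,5,9-tetramethyl-6-{[(2Z)-2-methylbut-2-enoyl]oxy}-2-oxo-2,4a,5,6,7,9a-hexahydro-1H-benzo[7]annulen-7-yl (2R,3R)-2,3-dimethyloxirane-2-carboxylate | C/C=C(/C)C(=O)O[C@H]1[C@H](OC(=O)[C@]2(C)O[C@@H]2C)C=C(C)[C@@H]2CC(=O)C(C)=C[C@@H]2C1(C)C | target

**Totals**
Total step count: 20. Longest linear sequence: 16 steps (steps 1–9, 11–14, 18–20, from (S)-carvone).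

**Three steps most likely to fail, with fallbacks**

Step 7 (Ireland–Claisen on a hindered tertiary allylic isobutyrate; risk of elimination instead of rearrangement, and step 6 before it is itself a hindered acylation). The fallback sets out from 7 and returns at 12. Heating 7 with N,N-dimethylacetamide dimethyl acetal in xylene at 140 °C (Eschenmoser–Claisen, no ester or strong base needed, same suprafacial cis delivery of a smaller two-carbon unit) gives 2-[(1S,4S,6R)-4-(TBSO)-3-methyl-6-(prop-1-en-2-yl)cyclohex-2-en-1-yl]-N,N-dimethylacetamide F1. The quaternary carbon is then built by enolate alkylation: LiN(i-Pr)2/MeI in THF at −78 °C gives the α-methyl amide, 2-[(1S,4S,6R)-4-(TBSO)-3-methyl-6-(prop-1-en-2-yl)cyclohex-2-en-1-yl]-N,N-dimethylpropanamide F2 (epimers at the α-carbon), and a second LiN(i-Pr)2/MeI round gives 2-[(1S,4S,6R)-4-(TBSO)-3-methyl-6-(prop-1-en-2-yl)cyclohex-2-en-1-yl]-N,N,2-trimethylpropanamide F3. LiH2NBH3 in THF reduces F3 to alcohol 12.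

Step 11 (air-sensitive allylborane and a very hindered neopentyl aldehyde; low conversion or eroded selectivity possible). The fallback sets out from 13 and returns at 24.
- Aldol: Evans syn-glycolate aldol of 13 with the dibutylboron enolate of (S)-4-benzyl-3-[(4-methoxybenzyloxy)acetyl]oxazolidin-2-one (Bu2BOTf, Et3N, CH2Cl2, −78 → 0 °C) sets the same two carbinol centres under auxiliary control and gives (4S)-4-benzyl-3-{(2S,3R)-3-hydroxy-2-(PMB-oxy)-4-methyl-4-[(1S,4S,6R)-4-(TBSO)-3-methyl-6-(prop-1-en-2-yl)cyclohex-2-en-1-yl]pentanoyl}oxazolidin-2-one F4.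
- Auxiliary removal: LiBH4 in THF/MeOH gives the (2R,3R)-2-(PMB-oxy)-4-methyl-4-(cyclohexenyl)pentane-1,3-diol F5.
- Oxidation: TEMPO/PhI(OAc)2 oxidises only the primary hydroxyl, giving the (2S,3R)-3-hydroxy-2-(PMB-oxy)-4-methyl-4-(cyclohexenyl)pentanal F6.
- Methylenation: non-basic Lombardo conditions (Zn, CH2Br2, TiCl4) give the PMB analogue of 18, (3R,4R)-4-(PMB-oxy)-2-methyl-2-(cyclohexenyl)hex-5-en-3-ol F7.
- Ring closure and acylation: metathesis as in step 12 gives the 7-O-PMB analogue of 19 F8, and angeloylation as in step 13 gives the 7-O-PMB analogue of 22 F9.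
- Deprotection: DDQ in CH2Cl2/pH 7 buffer removes the PMB group to give 24.

Step 13 (acylation of a neopentyl-type secondary alcohol with angelic acid; risk of no reaction or of tiglate formation). The fallback sets out from 19 and returns at 22. Esterifying 19 with the smaller, saturated 2-[bis(2,2,2-trifluoroethoxy)phosphoryl]propanoic acid (DCC, DMAP, CH2Cl2) gives the 6-O-{2-[bis(2,2,2-trifluoroethoxy)phosphoryl]propanoyl} ester of 19 F10. Still–Gennari olefination of F10 with acetaldehyde (KN(SiMe3)2, 18-crown-6, THF, −78 °C; no ketone is present at this stage) then builds the Z-trisubstituted enoate on the molecule and gives 22.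

**Further compounds**
F1 | step 7 | 2-[(1S,4S,6R)-4-(TBSO)-3-methyl-6-(prop-1-en-2-yl)cyclohex-2-en-1-yl]-N,N-dimethylacetamide | C=C(C)[C@@H]1C[C@H](O[Si](C)(C)C(C)(C)C)C(C)=C[C@@H]1CC(=O)N(C)C
F2 | step 7 | 2-[(1S,4S,6R)-4-(TBSO)-3-methyl-6-(prop-1-en-2-yl)cyclohex-2-en-1-yl]-N,N-dimethylpropanamide (α-epimers) | C=C(C)[C@@H]1C[C@H](O[Si](C)(C)C(C)(C)C)C(C)=C[C@@H]1C(C)C(=O)N(C)C
F3 | step 7 | 2-[(1S,4S,6R)-4-(TBSO)-3-methyl-6-(prop-1-en-2-yl)cyclohex-2-en-1-yl]-N,N,2-trimethylpropanamide | C=C(C)[C@@H]1C[C@H](O[Si](C)(C)C(C)(C)C)C(C)=C[C@@H]1C(C)(C)C(=O)N(C)C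
F4 | step 11 | (4S)-4-benzyl-3-{(2S,3R)-3-hydroxy-2-(PMB-oxy)-4-methyl-4-[(1S,4S,6R)-4-(TBSO)-3-methyl-6-(prop-1-en-2-yl)cyclohex-2-en-1-yl]pentanoyl}oxazolidin-2-one | C=C(C)[C@@H]1C[C@H](O[Si](C)(C)C(C)(C)C)C(C)=C[C@@H]1C(C)(C)[C@@H](O)[C@H](OCc1ccc(OC)cc1)C(=O)N1[C@@H](Cc2ccccc2)COC1=O
F5 | step 11 | (2R,3R)-2-(PMB-oxy)-4-methyl-4-[(1S,4S,6R)-4-(TBSO)-3-methyl-6-(prop-1-en-2-yl)cyclohex-2-en-1-yl]pentane-1,3-diol | C=C(C)[C@@H]1C[C@H](O[Si](C)(C)C(C)(C)C)C(C)=C[C@@H]1C(C)(C)[C@@H](O)[C@H](OCc1ccc(OC)cc1)CO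
F6 | step 11 | (2S,3R)-3-hydroxy-2-(PMB-oxy)-4-methyl-4-[(1S,4S,6R)-4-(TBSO)-3-methyl-6-(prop-1-en-2-yl)cyclohex-2-en-1-yl]pentanal | C=C(C)[C@@H]1C[C@H](O[Si](C)(C)C(C)(C)C)C(C)=C[C@@H]1C(C)(C)[C@@H](O)[C@H](OCc1ccc(OC)cc1)C=O
F7 | step 11 | (3R,4R)-4-(PMB-oxy)-2-methyl-2-[(1S,4S,6R)-4-(TBSO)-3-methyl-6-(prop-1-en-2-yl)cyclohex-2-en-1-yl]hex-5-en-3-ol | C=C(C)[C@@H]1C[C@H](O[Si](C)(C)C(C)(C)C)C(C)=C[C@@H]1C(C)(C)[C@@H](O)[C@H](OCc1ccc(OC)cc1)C=C
F8 | step 11 | (2S,4aS,6R,7R,9aR)-2-(TBSO)-7-(PMB-oxy)-3,5,5,9-tetramethyl-2,4a,5,6,7,9a-hexahydro-1H-benzo[7]annulen-6-ol | O[C@H]1[C@H](OCc3ccc(OC)cc3)C=C(C)[C@@H]2C[C@H](O[Si](C)(C)C(C)(C)C)C(C)=C[C@@H]2C1(C)C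
F9 | step 11 | (2S,4aS,6R,7R,9aR)-2-(TBSO)-7-(PMB-oxy)-3,5,5,9-tetramethyl-2,4a,5,6,7,9a-hexahydro-1H-benzo[7]annulen-6-yl (2Z)-2-methylbut-2-enoate | C/C=C(/C)C(=O)O[C@H]1[C@H](OCc3ccc(OC)cc3)C=C(C)[C@@H]2C[C@H](O[Si](C)(C)C(C)(C)C)C(C)=C[C@@H]2C1(C)C
F10 | step 13 | (2S,4aS,6R,7R,9aR)-2-(TBSO)-7-(methoxymethoxy)-3,5,5,9-tetramethyl-2,4a,5,6,7,9a-hexahydro-1H-benzo[7]annulen-6-yl 2-[bis(2,2,2-trifluoroethoxy)phosphoryl]propanoate (epimers at the α-carbon) | CC(C(=O)O[C@H]1[C@H](OCOC)C=C(C)[C@@H]2C[C@H](O[Si](C)(C)C(C)(C)C)C(C)=C[C@@H]2C1(C)C)P(=O)(OCC(F)(F)F)OCC(F)(F)F
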